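Retrosynthesis: the N–CH3 bond and all benzyl groups are cut last; then the pyrrolidine N–C2 bond, back to an (E)-8-alkenyl-7-hydroxyflavone with a benzyl carbamate on the chain; then the C8–alkenyl bond; then the O1–C2 bond of ring C and the aryl–carbonyl bond to ring A.
Forward: ring A is oxygenated from 2-methoxyresorcinol by C–H borylation/oxidation, brominated and acylated to an ortho-hydroxyaryl ynone; ring C closes to the flavone; C8 is iodinated and coupled with the aminobutenyl boronate; the pyrrolidine closes in the penultimate step.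
Enabling feature: the free 7-OH is ortho to C8 of ring A, so the C8 styrene can be protonated to an ortho-quinone methide (C7=O, C8=Cα) whose exocyclic carbon becomes pyrrolidine C2.
Stereochemistry: the single stereocentre (pyrrolidine C2, R) is set in that ring closure by a chiral phosphoric acid and is carried through the neutral, room-temperature final step.
Key step: step 12

Assumption: the enantiomer of the acid is chosen so that it delivers the (2R) product.

Step 1
Reactants: 1 2-methoxybenzene-1,3-diol
Product: 2 2-methoxy-1,3-bis(methoxymethoxy)benzene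
Conditions: NaH (2.4 equiv), MOMCl (2.4 equiv), DMF, 0 °C to rt
Reagents that add atoms: chloromethyl methyl ether, COCCl
Why: Williamson-type O-alkylation of both phenoxides gives the bis(MOM) ether, which withstands iridium catalysis, organolithium reagents and amines and can later be removed with dilute acid without touching a benzyl ether.

Step 2
Reactants: 2 2-methoxy-1,3-bis(methoxymethoxy)benzene
Product: 4 4-methoxy-3,5-bis(methoxymethoxy)phenol, via aryl pinacol boronate 3 (not isolated)
Conditions: [Ir(OMe)(cod)]2 (1.5 mol %), 4,4'-di-tert-butyl-2,2'-bipyridine (3 mol %), B2pin2 (0.6 equiv), THF, 80 °C; then NaBO3·4H2O, THF/H2O, rt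
Reagents that add atoms: sodium perborate, [Na+].[O-]OB=O
Why: Iridium-catalysed aromatic C–H borylation is sterically controlled and should therefore attack only C5, the one ring C–H without an ortho substituent, and perborate oxidation of the C–B bond (1,2-aryl shift to oxygen) converts boronate 3 into the phenol in the same flask.

Step 3
Reactants: 4 4-methoxy-3,5-bis(methoxymethoxy)phenol
Product: 5 2-bromo-4-methoxy-3,5-bis(methoxymethoxy)phenol
Conditions: NBS (1.0 equiv), CH2Cl2, −78 to −20 °C
Reagents that add atoms: N-bromosuccinimide, O=C1CCC(=O)N1Br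
Why: Electrophilic aromatic bromination of this electron-rich phenol can occur only at the two equivalent positions ortho to the OH, and one equivalent of NBS at low temperature should stop at the monobromide.

Step 4
Reactants: 6 1-(benzyloxy)-4-ethynylbenzene
Product: 8 3-[4-(benzyloxy)phenyl]-N-methoxy-N-methylprop-2-ynamide, via lithium acetylide 7 (not isolated)
Conditions: n-BuLi (1.05 equiv), THF, −78 °C; then ClC(O)N(OMe)Me, −78 to 0 °C
Reagents that add atoms: N-methoxy-N-methylcarbamoyl chloride, CON(C)C(=O)Cl
Why: Deprotonation of the terminal alkyne and acylation of the acetylide by the carbamoyl chloride (nucleophilic acyl substitution) is the standard way to an alkynyl N-methoxy-N-methylamide.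

Step 5
Reactants: 5 2-bromo-4-methoxy-3,5-bis(methoxymethoxy)phenol; 8 3-[4-(benzyloxy)phenyl]-N-methoxy-N-methylprop-2-ynamide
Product: 10 3-[4-(benzyloxy)phenyl]-1-[2-hydroxy-5-methoxy-4,6-bis(methoxymethoxy)phenyl]prop-2-yn-1-one, via dilithiated phenol 9 (not isolated)
Conditions: 5, n-BuLi (2.1 equiv), THF, −78 °C; then 8, −78 to −20 °C; AcOH quench at −78 °C
Reagents that add atoms: none
Why: Deprotonation of the OH followed by bromine–lithium exchange gives the ortho-lithio phenolate 9, whose addition to the N-methoxy-N-methylamide stops at the chelated tetrahedral adduct (Weinreb ketone synthesis), so one acyl group is placed next to the only free OH.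

Step 6
Reactants: 10 3-[4-(benzyloxy)phenyl]-1-[2-hydroxy-5-methoxy-4,6-bis(methoxymethoxy)phenyl]prop-2-yn-1-one
Product: 12 2-[4-(benzyloxy)phenyl]-6-methoxy-5,7-bis(methoxymethoxy)-4H-chromen-4-one, via diethylamino enone 11 (not isolated)
Conditions: Et2NH (5 equiv), EtOH, 60 °C
Reagents that add atoms: none
Why: Conjugate addition of diethylamine to the ynone gives enaminone 11, and the only free phenol (the other two oxygens are still MOM ethers) then displaces the amine by 6-endo addition–elimination, which closes ring C as the flavone with the methoxy group necessarily at C6 and avoids the 5-exo aurone pathway.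

Step 7
Reactants: 12 2-[4-(benzyloxy)phenyl]-6-methoxy-5,7-bis(methoxymethoxy)-4H-chromen-4-one
Product: 13 2-[4-(benzyloxy)phenyl]-5,7-dihydroxy-6-methoxy-4H-chromen-4-one
Conditions: 3 M aq. HCl, MeOH/THF, 50 °C
Reagents that add atoms: none
Why: Acid-catalysed acetal methanolysis removes both MOM groups, while the benzyl ether, the methyl ether and the closed flavone are stable to dilute HCl at this temperature.

Step 8
Reactants: 13 2-[4-(benzyloxy)phenyl]-5,7-dihydroxy-6-methoxy-4H-chromen-4-one
Product: 14 2-[4-(benzyloxy)phenyl]-5,7-dihydroxy-8-iodo-6-methoxy-4H-chromen-4-one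
Conditions: NIS (1.05 equiv), DMF, 0 °C to rt, dark
Reagents that add atoms: N-iodosuccinimide, O=C1CCC(=O)N1I
Why: Electrophilic aromatic iodination should take place at C8, the only unsubstituted position of ring A and one activated by the 7-OH, the 5-OH and the ring oxygen, whereas ring B is deactivated by the enone and has no free phenol.

Step 9
Reactants: 15 but-3-yn-1-amine hydrochloride
Product: 16 benzyl but-3-yn-1-ylcarbamate
Conditions: CbzCl (1.05 equiv), NaHCO3 (2.5 equiv), THF/H2O, 0 °C to rt
Reagents that add atoms: benzyl chloroformate, O=C(Cl)OCc1ccccc1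
Why: Schotten–Baumann N-acylation of the amine gives the benzyl carbamate whose N–H is the nucleophile of the ring closure.

Step 10
Reactants: 16 benzyl but-3-yn-1-ylcarbamate
Product: 17 benzyl [(3E)-4-(4,4,5,5-tetramethyl-1,3,2-dioxaborolan-2-yl)but-3-en-1-yl]carbamate
Conditions: HBpin (1.2 equiv), Cp2Zr(H)Cl (5 mol %), Et3N (10 mol %), neat, 60 °C
Reagents that add atoms: pinacolborane, CC1(C)OBOC1(C)C
Why: Zirconium-catalysed hydroboration of the terminal alkyne (syn hydrozirconation, then zirconium-to-boron exchange) should give only the terminal (E)-alkenyl boronate and tolerates the carbamate N–H.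

Step 11
Reactants: 14 2-[4-(benzyloxy)phenyl]-5,7-dihydroxy-8-iodo-6-methoxy-4H-chromen-4-one; 17 benzyl [(3E)-4-(4,4,5,5-tetramethyl-1,3,2-dioxaborolan-2-yl)but-3-en-1-yl]carbamate
Product: 18 benzyl [(3E)-4-{2-[4-(benzyloxy)phenyl]-5,7-dihydroxy-6-methoxy-4-oxo-4H-chromen-8-yl}but-3-en-1-yl]carbamate
Conditions: Pd(OAc)2 (5 mol %), SPhos (10 mol %), K3PO4 (4 equiv), 1,4-dioxane/H2O 5:1, 80 °C; work-up at pH 6–7
Reagents that add atoms: none
Why: Suzuki–Miyaura coupling with a bulky electron-rich biaryl phosphine is suited to the doubly ortho-substituted aryl iodide, tolerates free phenols and the carbamate N–H, and transfers the alkenyl group with retention of its E geometry, while the near-neutral work-up avoids premature acid-induced cyclisation.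

Step 12
Reactants: 18 benzyl [(3E)-4-{2-[4-(benzyloxy)phenyl]-5,7-dihydroxy-6-methoxy-4-oxo-4H-chromen-8-yl}but-3-en-1-yl]carbamate
Product: 20 benzyl (2R)-2-{2-[4-(benzyloxy)phenyl]-5,7-dihydroxy-6-methoxy-4-oxo-4H-chromen-8-yl}pyrrolidine-1-carboxylate, via ortho-quinone methide 19 (not isolated)
Conditions: 3,3'-bis(2,4,6-triisopropylphenyl)-1,1'-binaphthyl-2,2'-diyl hydrogen phosphate (10 mol %, the enantiomer that gives (2R)-20), 4 Å MS, 1,2-dichloroethane, 40 °C
Reagents that add atoms: none
Why: The acid protonates the styrene carbon remote from ring A while its phosphoryl oxygen accepts the hydrogen bond of the 7-OH, which gives ortho-quinone methide 19 (C7=O, C8=Cα) held on the chiral phosphate; the carbamate N–H, bound to the same phosphate, then adds to the exocyclic carbon and ring A regains aromaticity. The closest known reaction type is the chiral phosphoric acid catalysed enantioselective hydrofunctionalisation of ortho-hydroxystyrenes through ortho-quinone methides, run here intramolecularly as an aza-Michael addition of a carbamate. The pyrrolidine closes in the 5-exo-trig mode, nitrogen attacking the exocyclic carbon of the C8=Cα bond. The new stereocentre, pyrrolidine C2 (R), is set by the catalyst, whose two-point binding of the quinone methide oxygen and the N–H between the 2,4,6-triisopropylphenyl groups should leave one face of Cα open to nitrogen. The step needs ionisation at this site only and attack by N, not O: C6 is blocked by the methoxy group, the 5-OH is tied to the C4 carbonyl, the 4'-oxygen is benzylated, and the carbamate oxygen could only close a seven-membered ring. The product carbamate is a poor leaving group under so weak an acid, so the stereocentre should not re-ionise.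

Step 13
Reactants: 20 benzyl (2R)-2-{2-[4-(benzyloxy)phenyl]-5,7-dihydroxy-6-methoxy-4-oxo-4H-chromen-8-yl}pyrrolidine-1-carboxylate
Product: 23 5,7-dihydroxy-2-(4-hydroxyphenyl)-6-methoxy-8-[(2R)-1-methylpyrrolidin-2-yl]-4H-chromen-4-one, via secondary amine 21 (not isolated), via N-hydroxymethyl amine 22 (not isolated)
Conditions: H2 (1 atm), 10 % Pd/C, 37 % aq. CH2O (5 equiv), MeOH/THF, rt
Reagents that add atoms: formaldehyde, C=O
Why: Hydrogenolysis over Pd/C cleaves the benzyl carbamate (with loss of CO2) and the benzyl ether, and the freed amine 21 is methylated in the same flask by reductive amination with formaldehyde through carbinolamine 22, under neutral room-temperature conditions that should leave the C2 stereocentre, the benzylic C–N bond and the C2–C3 double bond of the flavone intact.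

Compound list
1 | 2-methoxybenzene-1,3-diol | COc1c(O)cccc1O | starting material
2 | 2-methoxy-1,3-bis(methoxymethoxy)benzene | COCOc1cccc(OCOC)c1OC | intermediate
3 | 2-[4-methoxy-3,5-bis(methoxymethoxy)phenyl]-4,4,5,5-tetramethyl-1,3,2-dioxaborolane | COCOc1cc(B2OC(C)(C)C(C)(C)O2)cc(OCOC)c1OC | intermediate
4 | 4-methoxy-3,5-bis(methoxymethoxy)phenol | COCOc1cc(O)cc(OCOC)c1OC | intermediate
5 | 2-bromo-4-methoxy-3,5-bis(methoxymethoxy)phenol | COCOc1cc(O)c(Br)c(OCOC)c1OC | intermediate
6 | 1-(benzyloxy)-4-ethynylbenzene | C#Cc1ccc(OCc2ccccc2)cc1 | starting material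
7 | lithium [4-(benzyloxy)phenyl]acetylide | [Li]C#Cc1ccc(OCc2ccccc2)cc1 | intermediate
8 | 3-[4-(benzyloxy)phenyl]-N-methoxy-N-methylprop-2-ynamide | CON(C)C(=O)C#Cc1ccc(OCc2ccccc2)cc1 | intermediate
9 | lithium 2-lithio-4-methoxy-3,5-bis(methoxymethoxy)phenolate | [Li]Oc1cc(OCOC)c(OC)c(OCOC)c1[Li] | intermediate
10 | 3-[4-(benzyloxy)phenyl]-1-[2-hydroxy-5-methoxy-4,6-bis(methoxymethoxy)phenyl]prop-2-yn-1-one | COCOc1cc(O)c(C(=O)C#Cc2ccc(OCc3ccccc3)cc2)c(OCOC)c1OC | intermediate
11 | (2E)-3-[4-(benzyloxy)phenyl]-3-(diethylamino)-1-[2-hydroxy-5-methoxy-4,6-bis(methoxymethoxy)phenyl]prop-2-en-1-one | CCN(CC)/C(=C/C(=O)c1c(O)cc(OCOC)c(OC)c1OCOC)c1ccc(OCc2ccccc2)cc1 | intermediate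
12 | 2-[4-(benzyloxy)phenyl]-6-methoxy-5,7-bis(methoxymethoxy)-4H-chromen-4-one | COCOc1cc2oc(-c3ccc(OCc4ccccc4)cc3)cc(=O)c2c(OCOC)c1OC | intermediate
13 | 2-[4-(benzyloxy)phenyl]-5,7-dihydroxy-6-methoxy-4H-chromen-4-one | COc1c(O)cc2oc(-c3ccc(OCc4ccccc4)cc3)cc(=O)c2c1O | intermediate
14 | 2-[4-(benzyloxy)phenyl]-5,7-dihydroxy-8-iodo-6-methoxy-4H-chromen-4-one | COc1c(O)c(I)c2oc(-c3ccc(OCc4ccccc4)cc3)cc(=O)c2c1O | intermediate
15 | but-3-yn-1-amine hydrochloride | C#CCCN.Cl | starting material
16 | benzyl but-3-yn-1-ylcarbamate | C#CCCNC(=O)OCc1ccccc1 | intermediate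
17 | benzyl [(3E)-4-(4,4,5,5-tetramethyl-1,3,2-dioxaborolan-2-yl)but-3-en-1-yl]carbamate | CC1(C)OB(/C=C/CCNC(=O)OCc2ccccc2)OC1(C)C | intermediate
18 | benzyl [(3E)-4-{2-[4-(benzyloxy)phenyl]-5,7-dihydroxy-6-methoxy-4-oxo-4H-chromen-8-yl}but-3-en-1-yl]carbamate | COc1c(O)c(/C=C/CCNC(=O)OCc2ccccc2)c2oc(-c3ccc(OCc4ccccc4)cc3)cc(=O)c2c1O | intermediate
19 | ortho-quinone methide: benzyl {4-[2-[4-(benzyloxy)phenyl]-5-hydroxy-6-methoxy-4,7-dioxo-4H-chromen-8(7H)-ylidene]butyl}carbamate, exocyclic C8=Cα geometry not defined | COC1=C(O)C2=C(OC(=CC2=O)c2ccc(OCc3ccccc3)cc2)C(=CCCCNC(=O)OCc2ccccc2)C1=O | intermediate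
20 | benzyl (2R)-2-{2-[4-(benzyloxy)phenyl]-5,7-dihydroxy-6-methoxy-4-oxo-4H-chromen-8-yl}pyrrolidine-1-carboxylate | COc1c(O)c([C@H]2CCCN2C(=O)OCc2ccccc2)c2oc(-c3ccc(OCc4ccccc4)cc3)cc(=O)c2c1O | intermediate
21 | 5,7-dihydroxy-2-(4-hydroxyphenyl)-6-methoxy-8-[(2R)-pyrrolidin-2-yl]-4H-chromen-4-one | COc1c(O)c([C@H]2CCCN2)c2oc(-c3ccc(O)cc3)cc(=O)c2c1O | intermediate
22 | 5,7-dihydroxy-8-[(2R)-1-(hydroxymethyl)pyrrolidin-2-yl]-2-(4-hydroxyphenyl)-6-methoxy-4H-chromen-4-one | COc1c(O)c([C@H]2CCCN2CO)c2oc(-c3ccc(O)cc3)cc(=O)c2c1O | intermediate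
23 | 5,7-dihydroxy-2-(4-hydroxyphenyl)-6-methoxy-8-[(2R)-1-methylpyrrolidin-2-yl]-4H-chromen-4-one | COc1c(O)c([C@H]2CCCN2C)c2oc(-c3ccc(O)cc3)cc(=O)c2c1O | target

Total step count: 13. Longest linear sequence: 10 steps (steps 1–3, 5–8 and 11–13); steps 4, 9 and 10 make the two side fragments.

Steps most likely to fail

Step 12. The phosphate may not distinguish the two faces of the quinone methide well enough, or the chromone-fused phenol may ionise too slowly under so weak an acid. The fallback sets out from 18 and uses a stronger achiral Brønsted acid (diphenyl phosphate or catalytic TfOH, 1,2-dichloroethane, rt), a known acid-catalysed intramolecular hydroamination of an electron-rich styrene by a carbamate. This should give the racemic pyrrolidine carbamate F1. Preparative chromatography on a chiral stationary phase then separates the (2R)-enantiomer, which is 20, from the (2S)-carbamate F2. F2 can be returned to the acid, where re-ionisation through 19 racemises it for another pass. The route is rejoined at 20.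

Step 11. Under base the iodide is an electron-rich phenoxide flanked by two ortho substituents, so transmetalation may stall and the iodine may be lost by protodehalogenation. The fallback sets out from 14 and masks the acidic 7-OH first: allyl bromide and K2CO3 in DMF should alkylate only the 7-oxygen (the 5-OH is chelated) to give 2-[4-(benzyloxy)phenyl]-5-hydroxy-8-iodo-6-methoxy-7-(prop-2-en-1-yloxy)-4H-chromen-4-one F3. Coupling of F3 with 17 under the conditions of step 11 gives the allyl-protected styrene, benzyl [(3E)-4-{2-[4-(benzyloxy)phenyl]-5-hydroxy-6-methoxy-4-oxo-7-(prop-2-en-1-yloxy)-4H-chromen-8-yl}but-3-en-1-yl]carbamate F4. The allyl ether is then removed under neutral conditions with Pd(PPh3)4 and morpholine in THF, which leave the benzyl carbamate, the benzyl ether and the styrene alone and involve no acid that could trigger a racemic cyclisation. The route is rejoined at 18.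

Step 5. Bromine–lithium exchange on the electron-rich phenolate may be incomplete, or the hindered aryllithium may add to the alkyne carbon of the ynamide and not to its carbonyl. The fallback sets out from 4 and replaces the organolithium chemistry by palladium catalysis. Iodination with NIS (CH2Cl2, −78 °C) gives 2-iodo-4-methoxy-3,5-bis(methoxymethoxy)phenol F5. Carbonylative Sonogashira coupling–annulation of F5 with alkyne 6 under CO (PdCl2(PPh3)2, Et2NH, 100 °C) then forms ynone 10 and enaminone 11 in the flask and closes them to the flavone. The route is rejoined at 12.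

Further compounds
F1 | step 12 | racemic benzyl 2-{2-[4-(benzyloxy)phenyl]-5,7-dihydroxy-6-methoxy-4-oxo-4H-chromen-8-yl}pyrrolidine-1-carboxylate | COc1c(O)c(C2CCCN2C(=O)OCc2ccccc2)c2oc(-c3ccc(OCc4ccccc4)cc3)cc(=O)c2c1O
F2 | step 12 | benzyl (2S)-2-{2-[4-(benzyloxy)phenyl]-5,7-dihydroxy-6-methoxy-4-oxo-4H-chromen-8-yl}pyrrolidine-1-carboxylate | COc1c(O)c([C@@H]2CCCN2C(=O)OCc2ccccc2)c2oc(-c3ccc(OCc4ccccc4)cc3)cc(=O)c2c1O
F3 | step 11 | 2-[4-(benzyloxy)phenyl]-5-hydroxy-8-iodo-6-methoxy-7-(prop-2-en-1-yloxy)-4H-chromen-4-one | COc1c(OCC=C)c(I)c2oc(-c3ccc(OCc4ccccc4)cc3)cc(=O)c2c1O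
F4 | step 11 | benzyl [(3E)-4-{2-[4-(benzyloxy)phenyl]-5-hydroxy-6-methoxy-4-oxo-7-(prop-2-en-1-yloxy)-4H-chromen-8-yl}but-3-en-1-yl]carbamate | COc1c(OCC=C)c(/C=C/CCNC(=O)OCc2ccccc2)c2oc(-c3ccc(OCc4ccccc4)cc3)cc(=O)c2c1O
F5 | step 5 | 2-iodo-4-methoxy-3,5-bis(methoxymethoxy)phenol | COCOc1cc(O)c(I)c(OCOC)c1OC
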